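What crept in the violet run was the product itself. From 12.0 min to 20.0 min it rose by 1.4 percentage points, while the lead of left-handed product over right-handed product shrank from 7.7 points to 2.1 points. Partner was the limiting reagent in violet, 0.16 M against 0.320 M of the two substrates together.

| flask | left-handed substrate | right-handed substrate | partner | precatalyst | remark | time |
|---|---|---|---|---|---|---|
| grey | 0.16 M | 0.16 M | 0.16 M | 0.99 mM | the very flask that is asked about, followed so far |  |
| violet | 0.16 M | 0.16 M | 0.16 M | 2 mM | run made earlier |  |
| flask | 0.16 M | 0.16 M | 0.160 M | 0.99 mM |  | 25 min |

- grey (time / s: left-handed product / %, right-handed product / %): 30.0: 2.1, 0; 60.0: 5.7, 0.2; 90.0: 10.9, 1.0; 120: 14.9, 1.7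
- violet (time / min: left-handed product / %, right-handed product / %): 4.00: 29.3, 7.0; 8.00: 29.4, 14.6; 12.0: 26.8, 19.1; 20.0: 24.7, 22.6

(scatter of a reading: 0.3 percentage points)

- free catalyst is single-handed; left-handed substrate and right-handed substrate are mirror images of each other, charged as a racemate, each of them at the stated concentration
- reactions considered so far: partner + free catalyst + left-handed substrate -> free catalyst + left-handed product; partner + free catalyst + right-handed substrate -> free catalyst + right-handed product; left-handed product <-> right-handed product; partner + precatalyst -> free catalyst + spent reagent; 2 free catalyst -> spent catalyst
- an excess is the difference of the two amounts in percent of their sum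
- an excess is below zero if the other one leads

1. excess of left-handed product over right-handed product in the product at 80 s
2. excess of left-handed product over right-handed product in the product at 25 min
3. part of the left-handed substrate and right-handed substrate charged together that has reacted at 25 min

I turned the question round. For the grey flask to hold a large excess at 25 min, a lead made early had to outlast the run, or fresh product had to keep renewing it. So I read from violet the time in which a lead falls to 0.368 of itself, and called it the memory time (a relaxation time):

memory time = interval / ln(earlier lead / later lead) = 6.16 min

The grey flask's 25 min is longer than that, by a factor of 4.06, so I took a late lead to be freshly fed, and replaced the feed by its mean: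

late lead ≈ mean late rise of product × memory time

For violet this gave 1.1 points, half of the lead I read at 20.0 min, so I allowed for that error. Carrying violet's rise over to the grey flask, I expected an excess between 2.28 % and 4.56 %.

The forecast gave 85 %, 4.6 % and 44.7 %, its late excess coming from “continued production plus racemisation”. Its late excess of 4.6 % lay close to my upper figure.

The grey flask gave 87.4 %, 3.02 % and 47.3 %, each forecast within its margin.

    partner + free catalyst + left-handed substrate → free catalyst + left-handed product (k = 5300 /M²/min)
    partner + free catalyst + right-handed substrate → free catalyst + right-handed product (k = 91.0 /M²/min)
    left-handed product ⇌ right-handed product (k = 0.0970 /min)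
    partner + precatalyst → free catalyst + spent reagent (k = 2.40 /M/min)
    2 free catalyst → spent catalyst (k = 17.0 /M/min)

The grey flask's conversion stood at 43.9 % at 12.5 min, and its mean rise from then to 25 min, times the memory time, gave a lead of 1.7 points, an excess of 3.50 %. In the neighbour with 0.64 M of partner, left-handed substrate stood at 0 % at 25.0 min, so the feed was right-handed. The rate of making right-handed product at that moment, from the constants, times the memory time, gave a right-handed lead of 3 points, an excess of 4.03 %; that flask showed an excess of 3.79 % of right-handed product.

Readings and results were computed for substances that don't exist; the scatter is artificial.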